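The oxirane is traced back to an E-trisubstituted C2'=C3' alkene, and that alkene is cut at both C1'–C2' and C3'–CH3. The feature exploited is that C3' bears a methyl group while C2' bears the C1'H2–O–C7 (coumarin ring) unit cis to it: the imprint of syn methyl–aluminium addition across a terminal C2'≡C3' alkyne followed by carbon capture at C2'. One operation thus unites the lactone alkyne, a methyl group and the coumarin chloromethyl ether and fixes the alkene geometry. The precursor is a (3R,5R)-5-propargyl-γ-butyrolactone from (R)-citramalic acid, its tertiary C7' hydroxyl masked as a triethylsilyl ether. Shi epoxidation and desilylation complete the route.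

Key step: step 8

Remark on the chemistry: side-chain atoms are numbered C1' (OCH2) to C8' (lactone C=O); C5' keeps one spatial arrangement from step 4 onwards, but its CIP label is R in every intermediate and S in the target, because the ranking of C4' against C6' changes.

Step 1
Reactants: 1 (R)-citramalic acid; 2 2,2-dimethoxypropane
Product: 3 2-[(4R)-2,2,4-trimethyl-5-oxo-1,3-dioxolan-4-yl]acetic acid
Conditions: 2,2-dimethoxypropane (5 equiv), PPTS (cat.), CH2Cl2, rt
Reagents that add atoms: 2,2-dimethoxypropane, COC(C)(C)OC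
Why: Acid-catalysed transketalisation engages only the α-hydroxy acid pair, which alone can close a five-membered 1,3-dioxolan-4-one, so the distal CH2CO2H stays free and the quaternary C7' centre is carried through untouched.

Step 2
Reactants: 3 2-[(4R)-2,2,4-trimethyl-5-oxo-1,3-dioxolan-4-yl]acetic acid
Product: 4 (5R)-5-(2-hydroxyethyl)-2,2,5-trimethyl-1,3-dioxolan-4-one
Conditions: BH3·THF (1.1 equiv), THF, 0 °C to rt; MeOH quench, evaporation
Reagents that add atoms: none
Why: Chemoselective borane reduction takes a free carboxylic acid through its acyloxyborane much faster than it touches the dioxolanone carbonyl, and the neutral methanol quench avoids acid-induced translactonisation of the new primary alcohol.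

Step 3
Reactants: 4 (5R)-5-(2-hydroxyethyl)-2,2,5-trimethyl-1,3-dioxolan-4-one
Product: 5 2-[(4R)-2,2,4-trimethyl-5-oxo-1,3-dioxolan-4-yl]acetaldehyde
Conditions: Dess–Martin periodinane (1.2 equiv), NaHCO3, CH2Cl2, 0 °C to rt
Reagents that add atoms: none
Why: Dess–Martin oxidation stops cleanly at the aldehyde, and the buffered, near-neutral medium should prevent β-elimination of the acetal oxygen and premature opening of the dioxolanone.

Step 4
Reactants: 5 2-[(4R)-2,2,4-trimethyl-5-oxo-1,3-dioxolan-4-yl]acetaldehyde; 6 allenylboronic acid pinacol ester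
Product: 9 (3R,5R)-3-hydroxy-3-methyl-5-(prop-2-yn-1-yl)oxolan-2-one, via homopropargylic pinacol borate 7 (not isolated), via homopropargylic alcohol 8 (not isolated)
Conditions: (R)-3,3'-bis(2,4,6-triisopropylphenyl)-1,1'-binaphthyl-2,2'-diyl hydrogen phosphate ((R)-TRIP, 0.1 equiv), 4 Å MS, toluene, −20 °C; then p-TsOH·H2O (0.2 equiv), THF–H2O, rt
Reagents that add atoms: allenylboronic acid pinacol ester, C=C=CB1OC(C)(C)C(C)(C)O1
Why: Chiral-phosphoric-acid-catalysed propargylboration transfers the propargyl group by SE2' from the allenylboronate through a closed six-membered transition state in which the (R)-acid is expected to expose the Re face of the aldehyde, setting C5' as R under catalyst control (C7' is remote), and after acidic hydrolysis of borate 7 the C5' hydroxyl of 8 attacks the activated dioxolanone carbonyl (5-exo-trig transacylation) and expels acetone to give the lactone.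

Step 5
Reactants: 9 (3R,5R)-3-hydroxy-3-methyl-5-(prop-2-yn-1-yl)oxolan-2-one; 10 triethylsilyl trifluoromethanesulfonate
Product: 11 (3R,5R)-3-methyl-5-(prop-2-yn-1-yl)-3-[(triethylsilyl)oxy]oxolan-2-one
Conditions: TESOTf (1.3 equiv), 2,6-lutidine (2 equiv), CH2Cl2, −78 to 0 °C
Reagents that add atoms: triethylsilyl trifluoromethanesulfonate, CC[Si](CC)(CC)OS(=O)(=O)C(F)(F)F
Why: Silyl triflate with a hindered pyridine base silylates even a tertiary α-hydroxy lactone while alkyne and lactone stay inert, and the triethylsilyl ether keeps an aluminium alkoxide from forming in step 8 yet can later be removed beside an epoxide.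

Step 6
Reactants: 12 7-hydroxy-8-methoxycoumarin; 13 chloromethyl methyl sulfide
Product: 14 8-methoxy-7-[(methylsulfanyl)methoxy]-2H-chromen-2-one
Conditions: NaH (1.1 equiv), MeSCH2Cl (1.2 equiv), NaI (0.1 equiv), DMF, 0 °C to rt
Reagents that add atoms: chloromethyl methyl sulfide, CSCCl
Why: Williamson O-alkylation of the acidic 7-hydroxycoumarin phenoxide with the α-chloro sulfide (iodide catalysis) gives the methylthiomethyl ether, and the coumarin lactone is stable to the non-nucleophilic base.

Step 7
Reactants: 14 8-methoxy-7-[(methylsulfanyl)methoxy]-2H-chromen-2-one; 15 sulfuryl chloride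
Product: 16 7-(chloromethoxy)-8-methoxy-2H-chromen-2-one
Conditions: SO2Cl2 (1.05 equiv), CH2Cl2, 0 °C; volatiles removed in vacuo, used crude at once
Reagents that add atoms: sulfuryl chloride, O=S(=O)(Cl)Cl
Why: Chlorinolysis of the O,S-acetal proceeds by S-chlorination and collapse of the chlorosulfonium ion to the aryloxymethyl cation, which chloride captures, while one equivalent at 0 °C should leave the electron-poor coumarin nucleus and its C3=C4 bond unchlorinated.

Step 8
Reactants: 11 (3R,5R)-3-methyl-5-(prop-2-yn-1-yl)-3-[(triethylsilyl)oxy]oxolan-2-one; 16 7-(chloromethoxy)-8-methoxy-2H-chromen-2-one; 17 trimethylaluminium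
Product: 19 8-methoxy-7-{[(2E)-3-methyl-4-{(2R,4R)-4-methyl-5-oxo-4-[(triethylsilyl)oxy]oxolan-2-yl}but-2-en-1-yl]oxy}-2H-chromen-2-one, via (E)-alkenyldimethylalane 18 (not isolated)
Conditions: Me3Al (3 equiv), Cp2ZrCl2 (0.2 equiv), H2O (1.5 equiv), CH2Cl2, −25 °C; volatiles and free Me3Al removed under high vacuum at 0 °C; then 16 (1.5 equiv), CH2Cl2, −20 to 0 °C; aq. potassium sodium tartrate
Reagents that add atoms: trimethylaluminium, C[Al](C)C; 7-(chloromethoxy)-8-methoxycoumarin 16, COc1c(OCCl)ccc2ccc(=O)oc12
Why: Zirconium-catalysed methylalumination adds CH3 and Al syn across the terminal alkyne, methyl going to the internal carbon C3' and aluminium to the terminal carbon C2', to give the (E)-alkenyldimethylalane 18 and the C3'–CH3 bond. Once free Me3Al has been pumped off, the Lewis-acidic alane ionises the α-chloro ether 16 and its sp2 carbon attacks the aryloxymethyl cation with retention of geometry, forming C1'–C2', so C1' ends cis to the methyl and trans to C4'. The closest known reaction is this same methylalumination followed by trapping of the alkenylalane with chloromethyl methyl ether or paraformaldehyde, and an aryloxymethyl chloride is another α-chloro ether of that class. No ring is closed and no stereocentre is created, and C5' and C7' take no part. The step needs internal-methyl regiochemistry and syn addition, secured by the unhindered terminal alkyne and by staying at or below 0 °C so that the alkenylmetal cannot isomerise, and it needs alkenyl-over-methyl transfer, which is inherent to alkenylalanes. The triethylsilyl ether prevents a competing aluminium alkoxide, and the low temperature together with removal of free Me3Al should keep the lactone and coumarin carbonyls from methyl addition and the electrophile from being consumed.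

Step 9
Reactants: 19 8-methoxy-7-{[(2E)-3-methyl-4-{(2R,4R)-4-methyl-5-oxo-4-[(triethylsilyl)oxy]oxolan-2-yl}but-2-en-1-yl]oxy}-2H-chromen-2-one; 20 potassium peroxymonosulfate (active component of Oxone)
Product: 21 8-methoxy-7-{[(2R,3R)-3-methyl-3-({(2R,4R)-4-methyl-5-oxo-4-[(triethylsilyl)oxy]oxolan-2-yl}methyl)oxiran-2-yl]methoxy}-2H-chromen-2-one
Conditions: D-fructose-derived ketone catalyst (1,2:4,5-di-O-isopropylidene-β-D-erythro-2,3-hexodiulo-2,6-pyranose, 0.3 equiv), Oxone (2KHSO5·KHSO4·K2SO4), K2CO3, Bu4NHSO4 (cat.), MeCN–CH2(OMe)2 / aq. Na2B4O7–disodium EDTA buffer, pH about 10.5, 0 °C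
Reagents that add atoms: potassium peroxymonosulfate, [K+].[O-]S(=O)(=O)OO
Why: In this Shi epoxidation the chiral dioxirane formed from the D-fructose-derived ketone attacks the electron-rich E-trisubstituted alkene through a spiro transition state on the face that gives the (2'R,3'R)-oxirane under catalyst control, the E geometry fixes C1' and C4' trans on the ring, and the electron-poor coumarin C3=C4 bond should not react.

Step 10
Reactants: 21 8-methoxy-7-{[(2R,3R)-3-methyl-3-({(2R,4R)-4-methyl-5-oxo-4-[(triethylsilyl)oxy]oxolan-2-yl}methyl)oxiran-2-yl]methoxy}-2H-chromen-2-one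
Product: 22 7-{[(2R,3R)-3-{[(2S,4R)-4-hydroxy-4-methyl-5-oxooxolan-2-yl]methyl}-3-methyloxiran-2-yl]methoxy}-8-methoxy-2H-chromen-2-one (CNP0128940.1)
Conditions: Bu4NF (1.5 equiv), AcOH (1.5 equiv), THF, 0 °C to rt
Reagents that add atoms: none
Why: Fluoride desilylation cleaves the Si–O bond, and the acetic acid buffer keeps the medium near neutral so that the liberated tertiary alkoxide is protonated before it can open the oxirane or either lactone.

Compound list
1 | (R)-citramalic acid | OC(=O)C[C@@](C)(O)C(=O)O | starting material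
2 | 2,2-dimethoxypropane | COC(C)(C)OC | starting material
3 | 2-[(4R)-2,2,4-trimethyl-5-oxo-1,3-dioxolan-4-yl]acetic acid | OC(=O)C[C@@]1(C)OC(C)(C)OC1=O | intermediate
4 | (5R)-5-(2-hydroxyethyl)-2,2,5-trimethyl-1,3-dioxolan-4-one | OCC[C@@]1(C)OC(C)(C)OC1=O | intermediate
5 | 2-[(4R)-2,2,4-trimethyl-5-oxo-1,3-dioxolan-4-yl]acetaldehyde | O=CC[C@@]1(C)OC(C)(C)OC1=O | intermediate
6 | allenylboronic acid pinacol ester | C=C=CB1OC(C)(C)C(C)(C)O1 | starting material
7 | (5R)-2,2,5-trimethyl-5-{(2R)-2-[(4,4,5,5-tetramethyl-1,3,2-dioxaborolan-2-yl)oxy]pent-4-yn-1-yl}-1,3-dioxolan-4-one | C#CC[C@@H](OB2OC(C)(C)C(C)(C)O2)C[C@@]1(C)OC(C)(C)OC1=O | intermediate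
8 | (5R)-5-[(2R)-2-hydroxypent-4-yn-1-yl]-2,2,5-trimethyl-1,3-dioxolan-4-one | C#CC[C@@H](O)C[C@@]1(C)OC(C)(C)OC1=O | intermediate
9 | (3R,5R)-3-hydroxy-3-methyl-5-(prop-2-yn-1-yl)oxolan-2-one | C#CC[C@@H]1C[C@@](C)(O)C(=O)O1 | intermediate
10 | triethylsilyl trifluoromethanesulfonate | CC[Si](CC)(CC)OS(=O)(=O)C(F)(F)F | starting material
11 | (3R,5R)-3-methyl-5-(prop-2-yn-1-yl)-3-[(triethylsilyl)oxy]oxolan-2-one | C#CC[C@@H]1C[C@@](C)(O[Si](CC)(CC)CC)C(=O)O1 | intermediate
12 | 7-hydroxy-8-methoxycoumarin | COc1c(O)ccc2ccc(=O)oc12 | starting material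
13 | chloromethyl methyl sulfide | CSCCl | starting material
14 | 8-methoxy-7-[(methylsulfanyl)methoxy]-2H-chromen-2-one | COc1c(OCSC)ccc2ccc(=O)oc12 | intermediate
15 | sulfuryl chloride | O=S(=O)(Cl)Cl | starting material
16 | 7-(chloromethoxy)-8-methoxy-2H-chromen-2-one | COc1c(OCCl)ccc2ccc(=O)oc12 | intermediate
17 | trimethylaluminium | C[Al](C)C | starting material
18 | dimethyl[(1E)-2-methyl-3-{(2R,4R)-4-methyl-5-oxo-4-[(triethylsilyl)oxy]oxolan-2-yl}prop-1-en-1-yl]alumane | C[Al](C)/C=C(\C)C[C@@H]1C[C@@](C)(O[Si](CC)(CC)CC)C(=O)O1 | intermediate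
19 | 8-methoxy-7-{[(2E)-3-methyl-4-{(2R,4R)-4-methyl-5-oxo-4-[(triethylsilyl)oxy]oxolan-2-yl}but-2-en-1-yl]oxy}-2H-chromen-2-one | COc1c(OC/C=C(\C)C[C@@H]2C[C@@](C)(O[Si](CC)(CC)CC)C(=O)O2)ccc2ccc(=O)oc12 | intermediate
20 | potassium peroxymonosulfate | [K+].[O-]S(=O)(=O)OO | starting material
21 | 8-methoxy-7-{[(2R,3R)-3-methyl-3-({(2R,4R)-4-methyl-5-oxo-4-[(triethylsilyl)oxy]oxolan-2-yl}methyl)oxiran-2-yl]methoxy}-2H-chromen-2-one | COc1c(OC[C@H]2O[C@]2(C)C[C@@H]2C[C@@](C)(O[Si](CC)(CC)CC)C(=O)O2)ccc2ccc(=O)oc12 | intermediate
22 | 7-{[(2R,3R)-3-{[(2S,4R)-4-hydroxy-4-methyl-5-oxooxolan-2-yl]methyl}-3-methyloxiran-2-yl]methoxy}-8-methoxy-2H-chromen-2-one | COc1c(OC[C@H]2O[C@]2(C)C[C@@H]2C[C@@](C)(O)C(=O)O2)ccc2ccc(=O)oc12 | target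

Total step count: 10. Longest linear sequence: 8 steps (steps 1–5, 8, 9, 10); steps 6 and 7 form the two-step coumarin branch.

Steps most likely to fail

Step 8. The coupling half may go wrong in several ways. The aryloxymethyl cation could alkylate the electron-rich ring of a second coumarin molecule, a methyl group could be transferred in place of the alkenyl group, or residual aluminium methyl species could use up the electrophile or attack a carbonyl. The fallback sets out from alkenylalane 18, made from 11 exactly as in step 8. Paraformaldehyde is added in CH2Cl2 at 0 °C to rt, and aqueous tartrate work-up should give (3R,5R)-5-[(2E)-4-hydroxy-2-methylbut-2-en-1-yl]-3-methyl-3-[(triethylsilyl)oxy]oxolan-2-one F1. A Mitsunobu etherification of this primary allylic alcohol with the acidic phenol 12 (PPh3, DIAD, THF, 0 °C) then forms the aryl ether by direct SN2 displacement and comes back to the route at 19.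

Step 4. Facial selectivity at C5' may be poor, because the catalyst has to overrule a β-branched, oxygenated aliphatic aldehyde and the pairing may be mismatched. The fallback sets out from 5 and gives up asymmetric induction for separation. A zinc Barbier propargylation (propargyl bromide, Zn, THF–aq. NH4Cl) should give 8 together with its C5' epimer, (5R)-5-[(2S)-2-hydroxypent-4-yn-1-yl]-2,2,5-trimethyl-1,3-dioxolan-4-one F2. The acid treatment of step 4 then lactonises both, giving 9 and (3R,5S)-3-hydroxy-3-methyl-5-(prop-2-yn-1-yl)oxolan-2-one F3. These are ring diastereomers and should separate on silica, so the fallback comes back to the route at 9.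

Step 9. Two things may go wrong here. Facial discrimination may be too low on an allylic aryl ether that also carries remote stereocentres, and the lactones may suffer partial hydrolysis during the basic biphasic oxidation. The fallback sets out from alkenylalane 18 and moves the stereocontrol to a hydroxyl-directed epoxidation. Paraformaldehyde capture gives the allylic alcohol F1, as in the fallback to step 8. A Sharpless asymmetric epoxidation (Ti(OiPr)4, D-(−)-diethyl tartrate, t-BuOOH, 4 Å MS, CH2Cl2, −20 °C) should then give (3R,5R)-5-{[(2R,3R)-3-(hydroxymethyl)-2-methyloxiran-2-yl]methyl}-3-methyl-3-[(triethylsilyl)oxy]oxolan-2-one F4. The D-tartrate is chosen because it is the enantiomer opposite to the one that gives (2S,3S)-epoxygeraniol. A Mitsunobu etherification of F4 with phenol 12 (PPh3, DIAD, THF, 0 °C) comes back to the route at 21.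

Further compounds
F1 | step 8 | (3R,5R)-5-[(2E)-4-hydroxy-2-methylbut-2-en-1-yl]-3-methyl-3-[(triethylsilyl)oxy]oxolan-2-one | C/C(=C\CO)C[C@@H]1C[C@@](C)(O[Si](CC)(CC)CC)C(=O)O1
F2 | step 4 | (5R)-5-[(2S)-2-hydroxypent-4-yn-1-yl]-2,2,5-trimethyl-1,3-dioxolan-4-one | C#CC[C@H](O)C[C@@]1(C)OC(C)(C)OC1=O
F3 | step 4 | (3R,5S)-3-hydroxy-3-methyl-5-(prop-2-yn-1-yl)oxolan-2-one | C#CC[C@H]1C[C@@](C)(O)C(=O)O1
F4 | step 9 | (3R,5R)-5-{[(2R,3R)-3-(hydroxymethyl)-2-methyloxiran-2-yl]methyl}-3-methyl-3-[(triethylsilyl)oxy]oxolan-2-one | OC[C@H]1O[C@]1(C)C[C@@H]1C[C@@](C)(O[Si](CC)(CC)CC)C(=O)O1
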